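In isochromene numbering, everything rests on disconnecting C1–C8a of ring B in the 4a,5-dihydro compound. With C4a–C5 saturated, ring A is a 2-acyloxy-2-methylcyclohexane-1,3-dione whose arms C5/C6 and C8a/C8 are mirror-related, so C7 is not yet stereogenic. The key step, a TiCl4-mediated intramolecular Claisen condensation of one arm's enolate onto a formate carried by the C3 oxygen, forms C1–C8a, closes ring B and sets C4a and C7 together, the (R)-C3 methyl choosing the arm. Its precursor is the dione bearing the linoleoyloxy group at C7 and, cis to it, an (R)-2-(formyloxy)propyl chain at C4a; it comes from an aryl Grignard, (R)-propylene oxide and a Birch reduction, and a final dehydrogenation installs C4a=C5.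

Key step: step 6

Assumption (remark on the chemistry): ring closure is taken to pass through the cis-fused chair that perpendicular attack on a ring A enolate imposes, in which the untouched arm C5 is axial on ring B; on this model it is the cis dione (acyloxy group and side chain on the same ring face) that relays (R)-C3 to (R)-C7 via (4aS), so the cis isomer is carried forward.

Step 1
Reactants: 1 5-bromo-1,3-dimethoxy-2-methylbenzene; 2 (R)-propylene oxide
Product: 4 (2R)-1-(3,5-dimethoxy-4-methylphenyl)propan-2-ol, via aryl Grignard reagent 3 (not isolated)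
Conditions: Mg, THF, reflux; then CuI (cat.), 2, THF, −30 to 0 °C; aq. NH4Cl
Reagents that add atoms: magnesium, [Mg] (its atom is held only in intermediate 3)
Why: Copper-catalysed Grignard opening of a terminal epoxide is an SN2 attack at the unsubstituted carbon, so the stereocentre of 2 is not touched and becomes the (R)-carbinol that will be C3.

Step 2
Reactants: 4 (2R)-1-(3,5-dimethoxy-4-methylphenyl)propan-2-ol
Product: 6 5-[(2R)-2-hydroxypropyl]-2-methylcyclohexane-1,3-dione, via bis-enol ether diene 5 (not isolated)
Conditions: Li, NH3(l), THF, t-BuOH, −78 to −33 °C; then 2 M HCl, THF, rt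
Reagents that add atoms: water, O
Why: Birch reduction of a resorcinol dimethyl ether puts the two new hydrogens on the carbons bearing the methyl group and the side chain (the methoxy carbons stay vinylic), and acid hydrolysis of the bis-enol ether gives the 2-methyl-1,3-dione; the carbinol centre is a spectator and the ring sp3 centres of 5 are erased by enolisation.

Step 3
Reactants: 6 5-[(2R)-2-hydroxypropyl]-2-methylcyclohexane-1,3-dione
Product: 7 (2R)-1-(4-methyl-3,5-dioxocyclohexyl)propan-2-yl formate
Conditions: HCO2H (98%), 50 °C; toluene azeotrope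
Reagents that add atoms: formic acid, O=CO
Why: Fischer-type esterification in neat formic acid formylates the secondary alcohol with retention (acyl–oxygen mode) and leaves the acidic, enolised dione alone, whereas activated formylating agents would also acylate its enol oxygen.

Step 4
Reactants: 7 (2R)-1-(4-methyl-3,5-dioxocyclohexyl)propan-2-yl formate
Product: 8 (2R)-1-(cis-4-hydroxy-4-methyl-3,5-dioxocyclohexyl)propan-2-yl formate
Conditions: dimethyldioxirane, acetone, 0 °C; chromatographic removal of the trans isomer
Reagents that add atoms: dimethyldioxirane, CC1(C)OO1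
Why: Dimethyldioxirane epoxidises the enol double bond of the 1,3-dione and the epoxide opens to the 2-hydroxy-1,3-dione (known hydroxylation of enolisable β-dicarbonyl compounds); the new C7–O bond can form on either face of the sofa-shaped enol, with at best a modest preference for axial entry anti to the ring flap (the cis isomer), so the purity of 8 is secured by separation from the trans isomer and not by the reaction itself.

Step 5
Reactants: 8 (2R)-1-(cis-4-hydroxy-4-methyl-3,5-dioxocyclohexyl)propan-2-yl formate; 9 linoleic acid
Product: 11 cis-5-[(2R)-2-(formyloxy)propyl]-2-methyl-1,3-dioxocyclohexan-2-yl (9Z,12Z)-octadeca-9,12-dienoate, via linoleoyl chloride 10 (not isolated)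
Conditions: 9, (COCl)2, N,N-dimethylformamide (cat.), CH2Cl2, 0 °C to rt; then 8, pyridine, 4-(dimethylamino)pyridine (cat.), CH2Cl2, 0 °C
Reagents that add atoms: oxalyl chloride, O=C(Cl)C(=O)Cl (its chlorine is held only in intermediate 10)
Why: Acyl chloride esterification under nucleophilic catalysis acylates the tertiary α-hydroxyl without touching the quaternary C7 centre, the low temperature holds back base-induced α-ketol rearrangement, and the skipped (Z,Z)-diene is inert in both stages.

Step 6
Reactants: 11 cis-5-[(2R)-2-(formyloxy)propyl]-2-methyl-1,3-dioxocyclohexan-2-yl (9Z,12Z)-octadeca-9,12-dienoate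
Product: 13 (3R,4aS,7R)-3,7-dimethyl-6,8-dioxo-4,4a,5,6,7,8-hexahydro-3H-isochromen-7-yl (9Z,12Z)-octadeca-9,12-dienoate, via cyclic lactol 12 (not isolated)
Conditions: TiCl4, Et3N, CH2Cl2 (0.01 M), −78 to −40 °C; aq. NH4Cl; then pyridinium p-toluenesulfonate (cat.), 4 Å MS, CH2Cl2, rt
Reagents that add atoms: none
Why: Proposed new method: TiCl4 and Et3N turn one of the two equivalent ketone arms of ring A into its trichlorotitanium enolate, whose carbon (the future C8a) adds to the TiCl4-activated formate carbonyl on the C3 oxygen to give lactol 12, and mild acid then expels water to leave the C1=C8a vinylogous ester; the closest known reaction type is the TiCl4–amine crossed Claisen formylation of ketones with formate esters, which has not been run intramolecularly to tell apart the arms of a 2,2-disubstituted 1,3-dione. Ring B closes 6-exo-trig at the formyl carbon through a chair in which attack is perpendicular to the ring A enolate, so the bicycle is cis-fused in the transition state and the unused arm C5 sits axial on the forming ring. The C3 methyl must then be equatorial, since an axial methyl would meet C5 in a syn-diaxial clash, and with (R)-C3 this fits only closure onto the arm that makes C4a (S): C4a is set by C3 through the chair. C7 becomes stereogenic in the same event because its two carbonyl arms stop being equivalent, and the cis relation of acyloxy group and side chain built into 11 converts (4aS) into (7R). The step needs arm selection (diastereotopic-group selectivity) and ketone-over-ester enolisation; the first is secured by the equatorial demand of the C3 methyl, the second by the higher acidity of the ring α-hydrogens at −78 °C, with high dilution holding back intermolecular aldol addition.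

Step 7
Reactants: 13 (3R,4aS,7R)-3,7-dimethyl-6,8-dioxo-4,4a,5,6,7,8-hexahydro-3H-isochromen-7-yl (9Z,12Z)-octadeca-9,12-dienoate
Product: 14 (3R,4aS,7R)-3,7-dimethyl-8-oxo-6-[(trimethylsilyl)oxy]-4,4a,7,8-tetrahydro-3H-isochromen-7-yl (9Z,12Z)-octadeca-9,12-dienoate
Conditions: Me3SiOTf, Et3N, CH2Cl2, 0 °C
Reagents that add atoms: trimethylsilyl trifluoromethanesulfonate, C[Si](C)(C)OS(=O)(=O)C(F)(F)F
Why: Soft enolisation (silyl enol ether formation) can only engage the C6 ketone toward C5, because C7 is quaternary and the C8 carbonyl is a vinylogous ester without α-hydrogens, so one regioisomer forms and no stereocentre is touched.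

Step 8
Reactants: 14 (3R,4aS,7R)-3,7-dimethyl-8-oxo-6-[(trimethylsilyl)oxy]-4,4a,7,8-tetrahydro-3H-isochromen-7-yl (9Z,12Z)-octadeca-9,12-dienoate
Product: 15 (3R,7R)-3,7-dimethyl-6,8-dioxo-3,4,7,8-tetrahydro-6H-isochromen-7-yl (9Z,12Z)-octadeca-9,12-dienoate
Conditions: 2-iodoxybenzoic acid–4-methoxypyridine N-oxide complex (IBX·MPO), DMSO/CH2Cl2, rt
Reagents that add atoms: none
Why: IBX-mediated dehydrogenation of a silyl enol ether gives the C4a=C5 enone at room temperature without metal hydrides or electrophilic selenium that could attack the skipped diene, and it removes the auxiliary C4a centre so that C3 and C7 remain as (3R,7R).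

Compound list
1 | 5-bromo-1,3-dimethoxy-2-methylbenzene | COc1cc(Br)cc(OC)c1C | starting material
2 | (R)-propylene oxide, (2R)-2-methyloxirane | C[C@@H]1CO1 | starting material
3 | (3,5-dimethoxy-4-methylphenyl)magnesium bromide (not isolated) | COc1cc([Mg]Br)cc(OC)c1C | intermediate
4 | (2R)-1-(3,5-dimethoxy-4-methylphenyl)propan-2-ol | C[C@@H](O)Cc1cc(OC)c(C)c(OC)c1 | intermediate
5 | (2R)-1-(3,5-dimethoxy-4-methylcyclohexa-2,5-dien-1-yl)propan-2-ol (ring cis/trans mixture, erased in the same step; not isolated) | C[C@@H](O)CC1C=C(OC)C(C)C(OC)=C1 | intermediate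
6 | 5-[(2R)-2-hydroxypropyl]-2-methylcyclohexane-1,3-dione (drawn as the diketone, largely enolised) | C[C@@H](O)CC1CC(=O)C(C)C(=O)C1 | intermediate
7 | (2R)-1-(4-methyl-3,5-dioxocyclohexyl)propan-2-yl formate | O=CO[C@H](C)CC1CC(=O)C(C)C(=O)C1 | intermediate
8 | (2R)-1-(cis-4-hydroxy-4-methyl-3,5-dioxocyclohexyl)propan-2-yl formate (hydroxyl and side chain on the same ring face) | O=CO[C@H](C)C[C@H]1CC(=O)[C@@](C)(O)C(=O)C1 | intermediate
9 | linoleic acid, (9Z,12Z)-octadeca-9,12-dienoic acid | CCCCC/C=C\C/C=C\CCCCCCCC(=O)O | starting material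
10 | linoleoyl chloride (not isolated) | CCCCC/C=C\C/C=C\CCCCCCCC(=O)Cl | intermediate
11 | cis-5-[(2R)-2-(formyloxy)propyl]-2-methyl-1,3-dioxocyclohexan-2-yl (9Z,12Z)-octadeca-9,12-dienoate (acyloxy group and side chain on the same ring face; key-step precursor) | O=CO[C@H](C)C[C@H]1CC(=O)[C@@](C)(OC(=O)CCCCCCC/C=C\C/C=C\CCCCC)C(=O)C1 | intermediate
12 | (3R,4aS,7R)-1-hydroxy-3,7-dimethyl-6,8-dioxooctahydro-1H-isochromen-7-yl (9Z,12Z)-octadeca-9,12-dienoate (lactol; C1 and C8a unassigned, both lost on dehydration; not isolated) | C[C@@H]1C[C@H]2CC(=O)[C@@](C)(OC(=O)CCCCCCC/C=C\C/C=C\CCCCC)C(=O)C2C(O)O1 | intermediate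
13 | (3R,4aS,7R)-3,7-dimethyl-6,8-dioxo-4,4a,5,6,7,8-hexahydro-3H-isochromen-7-yl (9Z,12Z)-octadeca-9,12-dienoate (key-step product) | C[C@@H]1C[C@H]2CC(=O)[C@@](C)(OC(=O)CCCCCCC/C=C\C/C=C\CCCCC)C(=O)C2=CO1 | intermediate
14 | (3R,4aS,7R)-3,7-dimethyl-8-oxo-6-[(trimethylsilyl)oxy]-4,4a,7,8-tetrahydro-3H-isochromen-7-yl (9Z,12Z)-octadeca-9,12-dienoate | C[C@@H]1C[C@H]2C=C(O[Si](C)(C)C)[C@@](C)(OC(=O)CCCCCCC/C=C\C/C=C\CCCCC)C(=O)C2=CO1 | intermediate
15 | (3R,7R)-3,7-dimethyl-6,8-dioxo-3,4,7,8-tetrahydro-6H-isochromen-7-yl (9Z,12Z)-octadeca-9,12-dienoate | CCCCC/C=C\C/C=C\CCCCCCCC(=O)O[C@]1(C)C(=O)C=C2C[C@@H](C)OC=C2C1=O | target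

Total step count: 8
Longest linear sequence: 8 steps (1 to 15; linoleic acid 9 enters at step 5)

Steps most likely to fail

1. Step 6 (the labelled step). What may go wrong: the enolate may close through the other arm or through boat-like geometries, so that arm selection erodes or inverts and C7 emerges partly or wholly epimeric. Enolisation of the linoleate α-position with attack on a ring ketone, or intermolecular aldol addition, may also outrun ring closure. The fallback uses known chemistry (oxidative dearomatisation to the azaphilone core); it sets out from 4 and comes back at 15.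
   - Vilsmeier–Haack formylation of 4 (POCl3, DMF; then K2CO3, MeOH to cleave any O-formate) should give 6-[(2R)-2-hydroxypropyl]-2,4-dimethoxy-3-methylbenzaldehyde F1.
   - BBr3 removes both methyl ethers, and the hydroxy aldehyde should close under the acidic work-up, with loss of water, to the quinone methide (3R)-8-hydroxy-3,7-dimethyl-3,4-dihydro-6H-isochromen-6-one F2.
   - Hydroxylative dearomatisation at C7 with IBX should give the tertiary alcohol as two C7 epimers, which are diastereomers because of C3 and are separated: the required (3R,7R)-7-hydroxy-3,7-dimethyl-3,4-dihydro-6H-isochromene-6,8(7H)-dione F3 and (3R,7S)-7-hydroxy-3,7-dimethyl-3,4-dihydro-6H-isochromene-6,8(7H)-dione F4.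
   - Acylation of F3 with linoleoyl chloride 10 (pyridine, 4-(dimethylamino)pyridine) gives 15.
   - This path gives up control at C7 but uses only established reaction types.

2. Step 4. What may go wrong: oxygen transfer to both faces of the enol with little discrimination, leaving the cis isomer as the minor component, and loss of material through α-ketol rearrangement during purification. The fallback recycles material instead of seeking selectivity; it sets out from 7 and comes back at 7. The co-formed trans isomer, (2R)-1-(trans-4-hydroxy-4-methyl-3,5-dioxocyclohexyl)propan-2-yl formate F5, is acetylated (Ac2O, pyridine, 4-(dimethylamino)pyridine) to (2R)-1-(trans-4-acetoxy-4-methyl-3,5-dioxocyclohexyl)propan-2-yl formate F6. SmI2 (THF–MeOH, −78 °C) then cleaves the α-acyloxy C–O bond reductively, a known reaction of α-acyloxy ketones, and returns dione 7 for another pass.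

3. Step 5. What may go wrong: base-induced α-ketol rearrangement (ring contraction) or retro-Claisen opening of the hydroxy dione may outpace acylation of the hindered tertiary hydroxyl. The fallback is a direct oxidative acyloxylation that avoids the free hydroxy dione; it sets out from 7 and comes back at 11. Ligand exchange of PhI(OAc)2 with linoleic acid 9 under reduced pressure gives [bis(linoleoyloxy)iodo]benzene F7. F7 transfers a linoleoyloxy group to C7 of the enolised dione 7, a known hypervalent-iodine α-acyloxylation of 1,3-dicarbonyl compounds. The cis isomer 11 is separated by chromatography from trans-5-[(2R)-2-(formyloxy)propyl]-2-methyl-1,3-dioxocyclohexan-2-yl (9Z,12Z)-octadeca-9,12-dienoate F8.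

Further compounds
F1 | step 6 | 6-[(2R)-2-hydroxypropyl]-2,4-dimethoxy-3-methylbenzaldehyde | C[C@@H](O)Cc1cc(OC)c(C)c(OC)c1C=O
F2 | step 6 | (3R)-8-hydroxy-3,7-dimethyl-3,4-dihydro-6H-isochromen-6-one | C[C@@H]1CC2=CC(=O)C(C)=C(O)C2=CO1
F3 | step 6 | (3R,7R)-7-hydroxy-3,7-dimethyl-3,4-dihydro-6H-isochromene-6,8(7H)-dione | C[C@@H]1CC2=CC(=O)[C@@](C)(O)C(=O)C2=CO1
F4 | step 6 | (3R,7S)-7-hydroxy-3,7-dimethyl-3,4-dihydro-6H-isochromene-6,8(7H)-dione | C[C@@H]1CC2=CC(=O)[C@](C)(O)C(=O)C2=CO1
F5 | step 4 | (2R)-1-(trans-4-hydroxy-4-methyl-3,5-dioxocyclohexyl)propan-2-yl formate | O=CO[C@H](C)C[C@@H]1CC(=O)[C@@](C)(O)C(=O)C1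
F6 | step 4 | (2R)-1-(trans-4-acetoxy-4-methyl-3,5-dioxocyclohexyl)propan-2-yl formate | O=CO[C@H](C)C[C@@H]1CC(=O)[C@@](C)(OC(C)=O)C(=O)C1
F7 | step 5 | [bis(linoleoyloxy)iodo]benzene | CCCCC/C=C\C/C=C\CCCCCCCC(=O)OI(OC(=O)CCCCCCC/C=C\C/C=C\CCCCC)c1ccccc1
F8 | step 5 | trans-5-[(2R)-2-(formyloxy)propyl]-2-methyl-1,3-dioxocyclohexan-2-yl (9Z,12Z)-octadeca-9,12-dienoate | O=CO[C@H](C)C[C@@H]1CC(=O)[C@@](C)(OC(=O)CCCCCCC/C=C\C/C=C\CCCCC)C(=O)C1
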